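**Strategy.** Ring A of the target carries the cinnamoyl carbon on C1', flanked by the C2' hydroxyl and the C6' methoxyl. Both the C1'–C(=O) and the C2'–O bond are therefore disconnected to a 3-methoxyaryne spanning C1'–C2' and one cinnamic acid: fluoride-triggered insertion of the aryne into the acid C–O bond should deliver chelated phenol and enone in one operation, the methoxyl steering oxygen to C2'. The aryne precursor is an ortho-silylaryl triflate made from 5-methoxyresorcinol, with the future C4' oxygen masked as a pivalate; its partner is O-pivaloyl (E)-4-hydroxycinnamic acid. Iodination at C3', Suzuki coupling with a cyclic (Z)-alkenylboron hemiester and methanolysis complete the route.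

Key step: step 5

Remark: ring A is numbered as in chalcones (C1' acyl carbon, C2' OH, C3' side chain, C4' OH, C5' H, C6' OCH3); ring B is the 4-hydroxyphenyl ring.

**Step 1**
Reactants: 1 5-methoxyresorcinol (5-methoxybenzene-1,3-diol)
Product: 2 4-bromo-5-methoxybenzene-1,3-diol
Conditions: NBS (1.0 equiv), THF, −78 °C
Reagents that add atoms: N-bromosuccinimide, O=C1CCC(=O)N1Br
Why: Electrophilic aromatic bromination: C4 and C6 are equivalent and each lies para to one hydroxyl and ortho to the other, so they should react ahead of the more crowded C2 between the two hydroxyls, while one equivalent of NBS at low temperature restrains dibromination.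

**Step 2**
Reactants: 2 4-bromo-5-methoxybenzene-1,3-diol
Product: 7 5-hydroxy-3-methoxy-2-(trimethylsilyl)phenyl trifluoromethanesulfonate, via bis(trimethylsilyl) ether 3 (not isolated), via aryllithium 4 (not isolated), via lithium ortho-silylphenoxide 5 (not isolated), via O-silylated aryl triflate 6 (not isolated)
Conditions: HMDS, THF, 70 °C, then concentrate; n-BuLi (1.1 equiv), THF, −78 °C; Tf2O (1.2 equiv), −78 °C; aq. NaHCO3; MeOH, citric acid (cat.), rt
Reagents that add atoms: hexamethyldisilazane, C[Si](C)(C)N[Si](C)(C)C; trifluoromethanesulfonic anhydride, O=S(=O)(OS(=O)(=O)C(F)(F)F)C(F)(F)F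
Why: Silylation followed by bromine–lithium exchange and a 1,3-retro-Brook shift: in aryllithium 4 only the C3 silyl ether is ortho to lithium, so one trimethylsilyl group should move from that oxygen to C4 and unmask lithium phenoxide 5 as the sole oxygen nucleophile for Tf2O, and the remote aryl O-silyl ether of 6 is then cleaved by mild acidic methanolysis, which should leave the ring-bound silyl group and the triflate untouched.

**Step 3**
Reactants: 7 5-hydroxy-3-methoxy-2-(trimethylsilyl)phenyl trifluoromethanesulfonate; 8 pivaloyl chloride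
Product: 9 3-methoxy-5-(pivaloyloxy)-2-(trimethylsilyl)phenyl trifluoromethanesulfonate
Conditions: Et3N, DMAP (cat.), CH2Cl2, 0 °C to rt
Reagents that add atoms: none
Why: DMAP-catalysed O-acylation (esterification) of the only free phenol, which is unhindered; a tertiary amine base does not trigger aryne formation from the silyl triflate.

**Step 4**
Reactants: 10 (E)-4-hydroxycinnamic acid; 8 pivaloyl chloride
Product: 11 (E)-3-[4-(pivaloyloxy)phenyl]prop-2-enoic acid
Conditions: NaOH (2.2 equiv), H2O/THF, 0 °C; then HCl to pH 2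
Reagents that add atoms: none
Why: Schotten–Baumann O-acylation: in aqueous alkali the phenoxide is far more nucleophilic than the carboxylate, any mixed anhydride is hydrolysed before acidification, and the E alkene is not touched.

**Step 5**
Reactants: 9 3-methoxy-5-(pivaloyloxy)-2-(trimethylsilyl)phenyl trifluoromethanesulfonate; 11 (E)-3-[4-(pivaloyloxy)phenyl]prop-2-enoic acid
Product: 16 (E)-1-[2-hydroxy-6-methoxy-4-(pivaloyloxy)phenyl]-3-[4-(pivaloyloxy)phenyl]prop-2-en-1-one, via cesium cinnamate salt 12 (not isolated), via aryne 13 (not isolated), via ortho-cesiated aryl ester 14 (not isolated), via cesium chalcone phenoxide 15 (not isolated)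
Conditions: 11 (1.5 equiv), Cs2CO3 (0.75 equiv), MeOH, 0 °C, then evaporate and dry in vacuo; 9 (1.0 equiv), CsF (3 equiv), THF, 80 °C, sealed tube; 0.5 M HCl, 0 °C
Reagents that add atoms: none
Why: Fluoride removes the trimethylsilyl group of 9 with loss of triflate to give aryne 13 across C1'–C2'; the carboxylate oxygen of 12 adds to C2', the aryne carbon remote from the methoxyl, because the aryl anion then develops at C1' beside the inductively withdrawing C6' oxygen. The ortho-metalated aryl ester 14 passes its acyl group from oxygen to C1' through a four-membered tetrahedral intermediate (an anionic Fries-type 1,3-shift), which forms the C1'–C(=O) bond and leaves the chelated phenoxide 15. The closest known reaction type is the fluoride-mediated insertion of arynes into the C–O bond of carboxylic acids to give ortho-hydroxyaryl ketones, which includes α,β-unsaturated acids. No ring is closed and no stereocentre is formed; the E alkene of 11 is carried through unchanged. The step needs regioselective carboxylate attack, secured by the C6' methoxyl on one flank of the aryne against a bare C3'–H on the other, and acyl transfer ahead of protonation, secured by the dry preformed cesium salt, which leaves no acidic proton in the flask. The same aprotic medium keeps 15 as the open phenoxide, since oxa-Michael closure to the flavanone would need a proton to trap the enolate, and the cold acidic quench then releases chalcone 16.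

**Step 6**
Reactants: 16 (E)-1-[2-hydroxy-6-methoxy-4-(pivaloyloxy)phenyl]-3-[4-(pivaloyloxy)phenyl]prop-2-en-1-one
Product: 17 (E)-1-[2-hydroxy-3-iodo-6-methoxy-4-(pivaloyloxy)phenyl]-3-[4-(pivaloyloxy)phenyl]prop-2-en-1-one
Conditions: NIS (1.05 equiv), DMF, rt, dark
Reagents that add atoms: N-iodosuccinimide, O=C1CCC(=O)N1I
Why: Electrophilic aromatic iodination: C3' is ortho to the chelated C2' hydroxyl and para to the C6' methoxyl, the position normally attacked in 2-hydroxy-4,6-dioxygenated aryl ketones, whereas C5', ring B and the enone are less activated, and the neutral medium should not promote closure to the flavanone.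

**Step 7**
Reactants: 18 ethyl propiolate
Product: 19 ethyl (Z)-3-iodoprop-2-enoate
Conditions: NaI, AcOH, 70 °C
Reagents that add atoms: sodium iodide, [Na+].[I-]
Why: Hydroiodination of an alkynoate: conjugate addition of iodide and protonation of the resulting allenolate on the face away from iodine should give the Z β-iodoacrylate under kinetic control.

**Step 8**
Reactants: 19 ethyl (Z)-3-iodoprop-2-enoate
Product: 20 (Z)-4-iodo-2-methylbut-3-en-2-ol
Conditions: MeMgBr (2.5 equiv), THF, −78 to 0 °C; aq. NH4Cl
Reagents that add atoms: methylmagnesium bromide, C[Mg]Br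
Why: Double Grignard addition to the ester gives the tertiary alcohol; at low temperature MeMgBr should neither exchange with the vinyl iodide nor add in conjugate fashion, so the Z geometry is kept.

**Step 9**
Reactants: 20 (Z)-4-iodo-2-methylbut-3-en-2-ol
Product: 22 5,5-dimethyl-1,2-oxaborol-2(5H)-ol, via dilithio alkoxide 21 (not isolated)
Conditions: n-BuLi (2.1 equiv), Et2O, −78 °C; B(OiPr)3, −78 °C to rt; 1 M HCl
Reagents that add atoms: triisopropyl borate, CC(C)OB(OC(C)C)OC(C)C; water, O
Why: Deprotonation of the alcohol and iodine–lithium exchange, which retains alkene geometry, give dianion 21, whose borylation with B(OiPr)3 and acidic hydrolysis furnish a boronic acid that closes onto the cis tertiary hydroxyl, the five-membered hemiester ring locking the Z configuration.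

**Step 10**
Reactants: 17 (E)-1-[2-hydroxy-3-iodo-6-methoxy-4-(pivaloyloxy)phenyl]-3-[4-(pivaloyloxy)phenyl]prop-2-en-1-one; 22 5,5-dimethyl-1,2-oxaborol-2(5H)-ol
Product: 23 (E)-1-{2-hydroxy-3-[(Z)-3-hydroxy-3-methylbut-1-en-1-yl]-6-methoxy-4-(pivaloyloxy)phenyl}-3-[4-(pivaloyloxy)phenyl]prop-2-en-1-one
Conditions: Pd(OAc)2 (5 mol%), SPhos (10 mol%), K3PO4 (3 equiv), dioxane/H2O (10:1), 50 °C
Reagents that add atoms: none
Why: Suzuki–Miyaura coupling: oxidative addition of the zerovalent palladium–SPhos species into the C3'–I bond, base-assisted transmetalation of the alkenyl group of 22 and reductive elimination all proceed with retention at the alkenyl carbon, so the Z geometry fixed by the ring of 22 is transferred to the side chain, and aqueous phosphate at 50 °C should spare the hindered pivalates.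

**Step 11**
Reactants: 23 (E)-1-{2-hydroxy-3-[(Z)-3-hydroxy-3-methylbut-1-en-1-yl]-6-methoxy-4-(pivaloyloxy)phenyl}-3-[4-(pivaloyloxy)phenyl]prop-2-en-1-one
Product: 24 target
Conditions: K2CO3 (3 equiv), MeOH, 0 °C to rt; pH 7 phosphate buffer
Reagents that add atoms: none
Why: Base-mediated methanolysis (transesterification) of the two aryl pivalates; the phenoxides formed disfavour oxa-Michael closure to the flavanone, and the buffered neutral work-up avoids acid-promoted cyclodehydration of the (Z)-hydroxyalkenyl phenol to a 2,2-dimethylchromene.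

**Compound list**

1 | 5-methoxyresorcinol (5-methoxybenzene-1,3-diol) | COc1cc(O)cc(O)c1 | starting material
2 | 4-bromo-5-methoxybenzene-1,3-diol | COc1cc(O)cc(O)c1Br | intermediate
3 | 2-bromo-1-methoxy-3,5-bis(trimethylsilyloxy)benzene | COc1cc(O[Si](C)(C)C)cc(O[Si](C)(C)C)c1Br | intermediate
4 | [2-methoxy-4,6-bis(trimethylsilyloxy)phenyl]lithium | COc1cc(O[Si](C)(C)C)cc(O[Si](C)(C)C)c1[Li] | intermediate
5 | lithium 3-methoxy-2-(trimethylsilyl)-5-(trimethylsilyloxy)phenolate | COc1cc(O[Si](C)(C)C)cc([O-])c1[Si](C)(C)C.[Li+] | intermediate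
6 | 3-methoxy-2-(trimethylsilyl)-5-(trimethylsilyloxy)phenyl trifluoromethanesulfonate | COc1cc(O[Si](C)(C)C)cc(OS(=O)(=O)C(F)(F)F)c1[Si](C)(C)C | intermediate
7 | 5-hydroxy-3-methoxy-2-(trimethylsilyl)phenyl trifluoromethanesulfonate | COc1cc(O)cc(OS(=O)(=O)C(F)(F)F)c1[Si](C)(C)C | intermediate
8 | pivaloyl chloride (2,2-dimethylpropanoyl chloride) | CC(C)(C)C(Cl)=O | starting material
9 | 3-methoxy-5-(pivaloyloxy)-2-(trimethylsilyl)phenyl trifluoromethanesulfonate | COc1cc(OC(=O)C(C)(C)C)cc(OS(=O)(=O)C(F)(F)F)c1[Si](C)(C)C | intermediate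
10 | (E)-4-hydroxycinnamic acid | OC(=O)/C=C/c1ccc(O)cc1 | starting material
11 | (E)-3-[4-(pivaloyloxy)phenyl]prop-2-enoic acid | OC(=O)/C=C/c1ccc(OC(=O)C(C)(C)C)cc1 | intermediate
12 | cesium (E)-3-[4-(pivaloyloxy)phenyl]prop-2-enoate | [Cs+].[O-]C(=O)/C=C/c1ccc(OC(=O)C(C)(C)C)cc1 | intermediate
13 | 3-methoxy-5-(pivaloyloxy)benzyne (1,2-didehydrobenzene) | COC1=CC(OC(=O)C(C)(C)C)=CC#C1 | intermediate
14 | 2-cesio-3-methoxy-5-(pivaloyloxy)phenyl (E)-3-[4-(pivaloyloxy)phenyl]prop-2-enoate | COc1cc(OC(=O)C(C)(C)C)cc(OC(=O)/C=C/c2ccc(OC(=O)C(C)(C)C)cc2)c1[Cs] | intermediate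
15 | cesium 3-methoxy-5-(pivaloyloxy)-2-{(E)-3-[4-(pivaloyloxy)phenyl]prop-2-enoyl}phenolate | COc1cc(OC(=O)C(C)(C)C)cc([O-])c1C(=O)/C=C/c1ccc(OC(=O)C(C)(C)C)cc1.[Cs+] | intermediate
16 | (E)-1-[2-hydroxy-6-methoxy-4-(pivaloyloxy)phenyl]-3-[4-(pivaloyloxy)phenyl]prop-2-en-1-one | COc1cc(OC(=O)C(C)(C)C)cc(O)c1C(=O)/C=C/c1ccc(OC(=O)C(C)(C)C)cc1 | intermediate
17 | (E)-1-[2-hydroxy-3-iodo-6-methoxy-4-(pivaloyloxy)phenyl]-3-[4-(pivaloyloxy)phenyl]prop-2-en-1-one | COc1cc(OC(=O)C(C)(C)C)c(I)c(O)c1C(=O)/C=C/c1ccc(OC(=O)C(C)(C)C)cc1 | intermediate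
18 | ethyl propiolate | CCOC(=O)C#C | starting material
19 | ethyl (Z)-3-iodoprop-2-enoate | CCOC(=O)/C=C\I | intermediate
20 | (Z)-4-iodo-2-methylbut-3-en-2-ol | CC(C)(O)/C=C\I | intermediate
21 | lithium (Z)-4-lithio-2-methylbut-3-en-2-olate | CC(C)(O[Li])/C=C\[Li] | intermediate
22 | 5,5-dimethyl-1,2-oxaborol-2(5H)-ol | CC1(C)C=CB(O)O1 | intermediate
23 | (E)-1-{2-hydroxy-3-[(Z)-3-hydroxy-3-methylbut-1-en-1-yl]-6-methoxy-4-(pivaloyloxy)phenyl}-3-[4-(pivaloyloxy)phenyl]prop-2-en-1-one | COc1cc(OC(=O)C(C)(C)C)c(/C=C\C(C)(C)O)c(O)c1C(=O)/C=C/c1ccc(OC(=O)C(C)(C)C)cc1 | intermediate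
24 | (E)-1-{2,4-dihydroxy-3-[(Z)-3-hydroxy-3-methylbut-1-en-1-yl]-6-methoxyphenyl}-3-(4-hydroxyphenyl)prop-2-en-1-one | COc1cc(O)c(/C=C\C(C)(C)O)c(O)c1C(=O)/C=C/c1ccc(O)cc1 | target

**Step count and risks**

Total steps: 11. Longest linear sequence: 7 steps (steps 1, 2, 3, 5, 6, 10, 11).

The three steps most likely to fail are steps 5, 10 and 1, in that order.

For step 5, the aryl anion may be protonated before the acyl group has moved to carbon, which would stop at the aryl ester. The phenoxide may also close onto the enone in the hot fluoride medium, so that the open chalcone is not obtained. The fallback builds 16 by a classical aldol route that sets out from 1 and comes back at 16. Friedel–Crafts C-acetylation of 1 (AcOH, BF3·OEt2, 90 °C) should give 1-(2,4-dihydroxy-6-methoxyphenyl)ethan-1-one F1 after separation from its 2,6-dihydroxy-4-methoxy isomer. Protection of the non-chelated para hydroxyl (MOMCl, iPr2NEt, CH2Cl2, 0 °C) gives 1-[2-hydroxy-6-methoxy-4-(methoxymethoxy)phenyl]ethan-1-one F2. Claisen–Schmidt condensation with commercial 4-(methoxymethoxy)benzaldehyde (KOH, EtOH/H2O, rt) gives (E)-1-[2-hydroxy-6-methoxy-4-(methoxymethoxy)phenyl]-3-[4-(methoxymethoxy)phenyl]prop-2-en-1-one F3. Acidic methanolysis (HCl, MeOH, 40 °C) gives (E)-1-(2,4-dihydroxy-6-methoxyphenyl)-3-(4-hydroxyphenyl)prop-2-en-1-one F4. Acylation of its two non-chelated phenols with 8 (2.1 equiv, Et3N, CH2Cl2, −10 °C) spares the chelated C2' hydroxyl and returns to 16.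

For step 10, oxidative addition at the iodide, which is flanked on both sides and carries an ortho phenoxide, may be slow. The alkenylboron partner may also be lost by protodeboronation in aqueous base, or the Z alkene may isomerise. The fallback is a base-free Stille coupling that sets out from 20 and comes back at 23. Dianion 21, generated as in step 9, is quenched with Bu3SnCl to give (Z)-2-methyl-4-(tributylstannyl)but-3-en-2-ol F5. This is coupled with 17 (Pd2(dba)3, AsPh3, NMP, 50 °C) with retention of alkene geometry to give 23.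

For step 1, the very electron-rich diol may be brominated with poor site selectivity (attack at C2 between the hydroxyls) or more than once. The fallback replaces innate selectivity by steric control; it sets out from 1 and comes back at 2. Silylation (TIPSCl, imidazole, DMF) gives 1-methoxy-3,5-bis(triisopropylsilyloxy)benzene F6, in which the position between the two bulky silyloxy groups is shielded. NBS (MeCN, 0 °C) should then brominate next to the methoxyl to give 2-bromo-1-methoxy-3,5-bis(triisopropylsilyloxy)benzene F7. TBAF (THF, 0 °C) removes both silyl groups and returns to 2.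

**Further compounds**

F1 | step 5 | 1-(2,4-dihydroxy-6-methoxyphenyl)ethan-1-one | COc1cc(O)cc(O)c1C(C)=O
F2 | step 5 | 1-[2-hydroxy-6-methoxy-4-(methoxymethoxy)phenyl]ethan-1-one | COCOc1cc(O)c(C(C)=O)c(OC)c1
F3 | step 5 | (E)-1-[2-hydroxy-6-methoxy-4-(methoxymethoxy)phenyl]-3-[4-(methoxymethoxy)phenyl]prop-2-en-1-one | COCOc1ccc(/C=C/C(=O)c2c(O)cc(OCOC)cc2OC)cc1
F4 | step 5 | (E)-1-(2,4-dihydroxy-6-methoxyphenyl)-3-(4-hydroxyphenyl)prop-2-en-1-one | COc1cc(O)cc(O)c1C(=O)/C=C/c1ccc(O)cc1
F5 | step 10 | (Z)-2-methyl-4-(tributylstannyl)but-3-en-2-ol | CCCC[Sn](CCCC)(CCCC)/C=C\C(C)(C)O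
F6 | step 1 | 1-methoxy-3,5-bis(triisopropylsilyloxy)benzene | COc1cc(O[Si](C(C)C)(C(C)C)C(C)C)cc(O[Si](C(C)C)(C(C)C)C(C)C)c1
F7 | step 1 | 2-bromo-1-methoxy-3,5-bis(triisopropylsilyloxy)benzene | COc1cc(O[Si](C(C)C)(C(C)C)C(C)C)cc(O[Si](C(C)C)(C(C)C)C(C)C)c1Br
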